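## Retrosynthetic overview

1. Target ⇐ hepta-MOM ether ⇐ Claisen–Schmidt enone formation between a ring-A methyl ketone and 4-(methoxymethoxy)benzaldehyde.
2. C4 aryl ketone ⇐ Pd/Cu acyl cross-coupling of a C4 thioester with a ring-C boronic acid, the latter made by Ir-catalysed C–H borylation of a 2-prenylresorcinol ether.
3. C5–ring B bond ⇐ Ni-catalysed decarboxylative arylation of a C5 acid. C3–ring A bond (key bond, sets C3) ⇐ Pd-catalysed stereoinvertive arylative opening of a bridged allylic γ-lactone by an arylzinc.
4. Lactone ⇐ iodolactonization and dehydroiodination of (1S,2S)-4-methylcyclohex-4-ene-1,2-dicarboxylic acid ⇐ auxiliary-controlled Diels–Alder reaction of isoprene with di-(−)-menthyl fumarate.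
5. Ring order: the cyclohexene is the only ring built (Diels–Alder, first); a temporary lactone ring is then closed and opened; all benzene rings are bought (resorcinol three times, 4-bromophenol once).

## Assumptions and conventions

- Assumption: the SMILES is binding, so the C4 aroyl group is 3,5-dihydroxy-4-prenylphenyl.
- Assumption: di-(−)-menthyl fumarate gives the (1S,2S) cycloadduct (both menthyl groups shield the same face); this is from memory, and (+)-menthol would be used if the opposite sense were found.
- Auxiliary, protecting-group and activating reagents are listed under "Reagents that add atoms" and are not numbered.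
- Cyclohexene locants (as in the target): C1 bears CH3, C1=C2 is the ring alkene, C3 bears ring A, C4 bears the carbonyl group, C5 bears ring B (or its carboxyl precursor), C6 is CH2.
- Ring A = 2,6-dioxygenated 3-acylphenyl; ring B = 2,4-dioxygenated phenyl; ring C = 3,5-dioxygenated 4-prenylphenyl; ring D = 4-oxygenated phenyl of the enone.
- MOM = methoxymethyl; TMSE = 2-(trimethylsilyl)ethyl.

## Route

Step 1
Reactants: 1 fumaryl chloride
Product: 2 di-(−)-menthyl fumarate
Conditions: (−)-menthol (2.1 equiv), Et3N, DMAP (cat.), CH2Cl2, 0 °C → rt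
Reagents that add atoms: (−)-menthol, CC(C)[C@@H]1CC[C@@H](C)C[C@H]1O
Why: DMAP-catalysed esterification of the diacid chloride (nucleophilic acyl substitution) is fast and leaves the E-alkene untouched; no stereocenter is formed.

Step 2
Reactants: 2 di-(−)-menthyl fumarate; 3 isoprene
Product: 4 di-(−)-menthyl (1S,2S)-4-methylcyclohex-4-ene-1,2-dicarboxylate
Conditions: Et2AlCl (2 equiv), toluene, −40 °C; 1 M HCl work-up
Reagents that add atoms: none
Why: Lewis acid-promoted asymmetric Diels–Alder reaction in which both menthyl groups shield the same face of the complexed fumarate, so isoprene adds to the open face and the E-geometry is transferred, setting C4 and C5 trans as (S,S), while the symmetric dienophile removes any regiochemical question.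

Step 3
Reactants: 4 di-(−)-menthyl (1S,2S)-4-methylcyclohex-4-ene-1,2-dicarboxylate
Product: 5 (1S,2S)-4-methylcyclohex-4-ene-1,2-dicarboxylic acid
Conditions: KOH, EtOH/H2O, reflux; then HCl to pH 1
Reagents that add atoms: potassium hydroxide, [K+].[OH-]
Why: Ester saponification releases the auxiliary, and because the trans-diacid is the thermodynamically preferred isomer the two stereocenters are not eroded.

Step 4
Reactants: 5 (1S,2S)-4-methylcyclohex-4-ene-1,2-dicarboxylic acid
Product: 6 iodolactone acid (γ-lactone from the C5 carboxyl to C1–O; iodine on C2 trans to the lactone oxygen; free C4 carboxyl on the face opposite the lactone bridge)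
Conditions: NaHCO3 (3 equiv), H2O; I2 (1.2 equiv), KI, 0 °C → rt, dark; then HCl to pH 2
Reagents that add atoms: iodine, II
Why: Iodolactonization in which the iodonium ion is opened at the tertiary carbon C1 (Markovnikov) by the only carboxylate that reaches it through a five-membered ring (the C5 carboxyl), with anti addition placing iodine on C2, which differentiates the two carboxyl groups and installs an allylic leaving group precursor.

Step 5
Reactants: 6 iodolactone acid
Product: 7 vinyl lactone acid (5-methyl-7-oxo-6-oxabicyclo[3.2.1]oct-3-ene-2-carboxylic acid; C2=C3 alkene; C4 carboxyl anti to the lactone bridge)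
Conditions: DBU (3 equiv), THF, 65 °C; then HCl to pH 2
Reagents that add atoms: none
Why: E2 dehydroiodination in which the only anti-periplanar β-hydrogen is the axial one on C3 (C1 has none), giving the C2=C3 alkene and hence a tertiary allylic lactone, while the carboxylate form of the C4 acid prevents α-deprotonation.

Step 6
Reactants: 7 vinyl lactone acid
Product: 8 TMSE ester of the vinyl lactone acid
Conditions: Me3SiCH2CH2OH, DCC, DMAP (cat.), CH2Cl2, 0 °C → rt
Reagents that add atoms: 2-(trimethylsilyl)ethanol, C[Si](C)(C)CCO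
Why: Steglich esterification masks the C4 carboxyl as an ester that is later removed by fluoride attack at silicon, not at the hindered carbonyl; no stereocenter is touched.

Step 7
Reactants: 9 resorcinol
Product: 10 1-(2,4-dihydroxyphenyl)ethanone
Conditions: AcOH, ZnCl2, 140 °C
Reagents that add atoms: acetic acid, CC(=O)O
Why: Nencki (Friedel–Crafts) acylation occurs at C4 of resorcinol, para to one hydroxyl and ortho to the other.

Step 8
Reactants: 10 1-(2,4-dihydroxyphenyl)ethanone
Product: 11 1-(2,4-dihydroxy-3-iodophenyl)ethanone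
Conditions: I2 (0.4 equiv), HIO3 (0.2 equiv), EtOH/H2O, 35 °C
Reagents that add atoms: iodine, II; iodic acid, O[I](=O)=O
Why: Electrophilic aromatic iodination with iodine and iodic acid goes selectively to C3, the position flanked by both hydroxyl groups, with iodic acid returning iodide to the active oxidation level.

Step 9
Reactants: 11 1-(2,4-dihydroxy-3-iodophenyl)ethanone
Product: 12 1-[3-iodo-2,4-bis(methoxymethoxy)phenyl]ethanone
Conditions: NaH (2.3 equiv), MOMCl (2.5 equiv), DMF, 0 °C → rt
Reagents that add atoms: chloromethyl methyl ether, COCCl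
Why: Williamson-type O-alkylation of both phenoxides (NaH also deprotonates the chelated 2-hydroxyl) gives the bis-MOM ether needed for the organometallic steps.

Step 10
Reactants: 8 TMSE ester of the vinyl lactone acid; 12 1-[3-iodo-2,4-bis(methoxymethoxy)phenyl]ethanone
Product: 14 (3S,4S,5S)-3-[3-acetyl-2,6-bis(methoxymethoxy)phenyl]-1-methyl-4-(TMSE-oxycarbonyl)cyclohex-1-ene-5-carboxylic acid (3,4-cis and 4,5-trans), via arylzinc iodide 13 (not isolated)
Conditions: 12 (1.5 equiv), Zn dust, LiCl, THF, 30 °C until 12 is consumed, decant; then 8, Pd2(dba)3 (2.5 mol %), P(2-furyl)3 (10 mol %), THF, 25 → 45 °C; cold 0.5 M HCl work-up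
Reagents that add atoms: zinc, [Zn] (present in 13 only)
Why: Proposed new method: zerovalent palladium ionizes the tertiary allylic lactone C–O bond from the face opposite the carboxylate (ring-opening oxidative addition), the arylzinc transmetalates, and aryl–allyl reductive elimination from palladium at the less substituted terminus C3 (not the methyl-bearing C1) delivers ring A anti to the departing carboxylate, hence cis to the C4 ester and trans to the C5 carboxyl, setting C3 (S) and forming the C1=C2 alkene while freeing the C5 acid for step 13; the closest known reactions are stereoinvertive Pd-catalysed allyl–aryl Negishi and Suzuki couplings of cyclic allylic esters and Pd- or Cu-mediated SN2' openings of simple vinyl lactones, which to my knowledge have not been shown for a bridged tertiary lactone with a ketone-bearing 2,6-dialkoxyarylzinc.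

Step 11
Reactants: 9 resorcinol
Product: 15 1,3-bis(methoxymethoxy)benzene
Conditions: MOMCl (2.4 equiv), i-Pr2NEt (3 equiv), CH2Cl2, 0 °C → rt
Reagents that add atoms: chloromethyl methyl ether, COCCl
Why: O-alkylation of both phenols gives the ether that serves as protecting group and as directing group in steps 12 and 16.

Step 12
Reactants: 15 1,3-bis(methoxymethoxy)benzene
Product: 16 1-iodo-2,4-bis(methoxymethoxy)benzene
Conditions: NIS (1.05 equiv), MeCN, 0 °C → rt
Reagents that add atoms: N-iodosuccinimide, O=C1CCC(=O)N1I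
Why: Electrophilic aromatic iodination occurs para to one MOM ether and ortho to the other, the position between the two ethers being sterically shielded.

Step 13
Reactants: 14 acid from step 10; 16 1-iodo-2,4-bis(methoxymethoxy)benzene
Product: 19 TMSE (3S,4R,5S)-3-[3-acetyl-2,6-bis(methoxymethoxy)phenyl]-5-[2,4-bis(methoxymethoxy)phenyl]-1-methylcyclohex-1-ene-4-carboxylate, via N-acyloxyphthalimide ester 17 (not isolated), via arylzinc iodide 18 (not isolated)
Conditions: 14, N-hydroxyphthalimide, DIC, DMAP (cat.), CH2Cl2, rt, filter and concentrate; 16 (3 equiv), Zn dust, LiCl, THF, 50 °C; then NiCl2·glyme (20 mol %), 4,4'-di-tert-butyl-2,2'-bipyridine (40 mol %), THF/DMF, 25 °C; cold 0.5 M HCl work-up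
Reagents that add atoms: N-hydroxyphthalimide, O=C1c2ccccc2C(=O)N1O (present in 17 only); zinc, [Zn] (present in 18 only)
Why: Nickel-catalysed decarboxylative Negishi arylation of a redox-active ester, in which single-electron reduction releases CO2 and a secondary C5 radical that is captured by the aryl–nickel species on the face opposite the C4 ester and the C3 aryl group, so ring B ends up trans to the C4 substituent (C5 S).

Step 14
Reactants: 19 TMSE ester from step 13
Product: 20 (3S,4R,5S)-3-[3-acetyl-2,6-bis(methoxymethoxy)phenyl]-5-[2,4-bis(methoxymethoxy)phenyl]-1-methylcyclohex-1-ene-4-carboxylic acid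
Conditions: TBAF (3 equiv), THF, 25 °C; aq. NH4Cl
Reagents that add atoms: none
Why: Fluoride-induced β-elimination of the 2-(trimethylsilyl)ethyl ester liberates the C4 acid without nucleophilic attack at the hindered carbonyl and without a base strong enough to epimerize C4.

Step 15
Reactants: 20 C4 acid
Product: 21 S-phenyl thioester of acid 20
Conditions: PhSH, DCC, DMAP (cat.), CH2Cl2, 0 °C → rt
Reagents that add atoms: thiophenol, Sc1ccccc1
Why: Steglich thioesterification gives the acyl electrophile for step 18, and C4 already has its more stable configuration so no epimerization is expected.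

Step 16
Reactants: 15 1,3-bis(methoxymethoxy)benzene; 22 prenyl bromide
Product: 24 1,3-bis(methoxymethoxy)-2-(3-methylbut-2-enyl)benzene, via aryllithium 23 (not isolated)
Conditions: n-BuLi (1.1 equiv), THF, 0 °C; CuI (10 mol %), then 22, −78 °C → rt
Reagents that add atoms: n-butyllithium, [Li]CCCC (Li present in 23 only)
Why: Directed ortho-metalation between the two MOM ethers followed by Cu-catalysed allylic substitution of prenyl bromide at its primary carbon installs the prenyl group at C2 of the resorcinol ring.

Step 17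
Reactants: 24 1,3-bis(methoxymethoxy)-2-(3-methylbut-2-enyl)benzene
Product: 26 [3,5-bis(methoxymethoxy)-4-(3-methylbut-2-enyl)phenyl]boronic acid, via pinacol boronate 25 (not isolated)
Conditions: [Ir(OMe)(cod)]2 (1.5 mol %), 4,4'-di-tert-butyl-2,2'-bipyridine (3 mol %), B2pin2 (0.55 equiv), THF, 60 °C; then NaIO4, NH4OAc, acetone/H2O, 25 °C
Reagents that add atoms: bis(pinacolato)diboron, CC1(C)OB(OC1(C)C)B1OC(C)(C)C(C)(C)O1; water, O
Why: Iridium-catalysed aromatic C–H borylation is sterically controlled and takes the only C–H without an ortho substituent (C5, meta to both ethers), a position not reachable by electrophilic substitution or ortho-lithiation, and periodate cleavage of the pinacol ester then gives the boronic acid.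

Step 18
Reactants: 21 S-phenyl thioester; 26 ring-C boronic acid
Product: 27 hexa-MOM diketone: (3S,4R,5S)-3-[3-acetyl-2,6-bis(methoxymethoxy)phenyl]-5-[2,4-bis(methoxymethoxy)phenyl]-1-methylcyclohex-1-en-4-yl 3,5-bis(methoxymethoxy)-4-prenylphenyl ketone
Conditions: Pd2(dba)3 (5 mol %), P(2-furyl)3 (20 mol %), copper thiophene-2-carboxylate Cu(O2CC4H3S) (CuTC, 1.6 equiv), THF, 50 °C
Reagents that add atoms: none
Why: Liebeskind–Srogl acyl cross-coupling, in which zerovalent palladium inserts into the C(acyl)–S bond, the copper carboxylate scavenges the thiolate and activates the boronic acid for transmetalation, and reductive elimination forms the aryl ketone under base-free conditions that leave C4, the acetyl group and the MOM ethers untouched.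

Step 19
Reactants: 28 4-bromophenol
Product: 29 1-bromo-4-(methoxymethoxy)benzene
Conditions: MOMCl (1.2 equiv), i-Pr2NEt (1.5 equiv), CH2Cl2, 0 °C → rt
Reagents that add atoms: chloromethyl methyl ether, COCCl
Why: O-alkylation of the phenol gives a base-stable ether that survives the lithiation of step 20.

Step 20
Reactants: 29 1-bromo-4-(methoxymethoxy)benzene
Product: 31 4-(methoxymethoxy)benzaldehyde, via aryllithium 30 (not isolated)
Conditions: n-BuLi, THF, −78 °C; DMF; aq. NH4Cl
Reagents that add atoms: N,N-dimethylformamide, CN(C)C=O; n-butyllithium, [Li]CCCC (Li present in 30 only)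
Why: Bromine–lithium exchange followed by Bouveault formylation with DMF gives the aldehyde.

Step 21
Reactants: 27 hexa-MOM diketone; 31 4-(methoxymethoxy)benzaldehyde
Product: 32 hepta-MOM ether of the target
Conditions: KOH (50% aq.), EtOH, 25 °C
Reagents that add atoms: none
Why: Claisen–Schmidt condensation in which only the methyl ketone enolizes readily, aldol addition to the non-enolizable aldehyde and E1cB dehydration give the E-enone, and the hindered C4–H is not scrambled because the 3,4-cis-4,5-trans isomer (equatorial acyl, pseudoaxial ring A) is expected to be the more stable one.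

Step 22
Reactants: 32 hepta-MOM ether of the target
Product: 33 target
Conditions: 3 M HCl (aq.), MeOH/THF, 40 °C
Reagents that add atoms: none
Why: Acid-catalysed acetal exchange with methanol removes all seven MOM groups as dimethoxymethane under conditions mild enough for the prenyl group, the enone and the three stereocenters.

## Compound list

1 | fumaryl chloride | O=C(Cl)/C=C/C(=O)Cl | starting material
2 | di-(−)-menthyl fumarate | CC(C)[C@@H]1CC[C@@H](C)C[C@H]1OC(=O)/C=C/C(=O)O[C@@H]1C[C@H](C)CC[C@H]1C(C)C | intermediate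
3 | isoprene | CC(=C)C=C | starting material
4 | di-(−)-menthyl (1S,2S)-4-methylcyclohex-4-ene-1,2-dicarboxylate | CC1=CC[C@H](C(=O)O[C@@H]2C[C@H](C)CC[C@H]2C(C)C)[C@@H](C(=O)O[C@@H]2C[C@H](C)CC[C@H]2C(C)C)C1 | intermediate
5 | (1S,2S)-4-methylcyclohex-4-ene-1,2-dicarboxylic acid | CC1=CC[C@H](C(=O)O)[C@@H](C(=O)O)C1 | intermediate
6 | iodolactone acid (4-iodo-5-methyl-7-oxo-6-oxabicyclo[3.2.1]octane-2-carboxylic acid) | C[C@]12C[C@H](C(=O)O1)[C@@H](C(=O)O)C[C@H]2I | intermediate
7 | vinyl lactone acid (5-methyl-7-oxo-6-oxabicyclo[3.2.1]oct-3-ene-2-carboxylic acid) | C[C@]12C[C@H](C(=O)O1)[C@@H](C(=O)O)C=C2 | intermediate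
8 | TMSE ester of the vinyl lactone acid | C[C@]12C[C@H](C(=O)O1)[C@@H](C(=O)OCC[Si](C)(C)C)C=C2 | intermediate
9 | resorcinol | Oc1cccc(O)c1 | starting material
10 | 1-(2,4-dihydroxyphenyl)ethanone | CC(=O)c1ccc(O)cc1O | intermediate
11 | 1-(2,4-dihydroxy-3-iodophenyl)ethanone | CC(=O)c1ccc(O)c(I)c1O | intermediate
12 | 1-[3-iodo-2,4-bis(methoxymethoxy)phenyl]ethanone | CC(=O)c1ccc(OCOC)c(I)c1OCOC | intermediate
13 | [3-acetyl-2,6-bis(methoxymethoxy)phenyl]zinc iodide | CC(=O)c1ccc(OCOC)c([Zn]I)c1OCOC | intermediate (not isolated)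
14 | (3S,4S,5S)-3-[3-acetyl-2,6-bis(methoxymethoxy)phenyl]-1-methyl-4-(TMSE-oxycarbonyl)cyclohex-1-ene-5-carboxylic acid | C[Si](C)(C)CCOC(=O)[C@H]1[C@@H](c2c(OCOC)ccc(C(C)=O)c2OCOC)C=C(C)C[C@@H]1C(=O)O | intermediate
15 | 1,3-bis(methoxymethoxy)benzene | COCOc1cccc(OCOC)c1 | intermediate
16 | 1-iodo-2,4-bis(methoxymethoxy)benzene | COCOc1ccc(I)c(OCOC)c1 | intermediate
17 | N-acyloxyphthalimide ester of acid 14 | C[Si](C)(C)CCOC(=O)[C@H]1[C@@H](c2c(OCOC)ccc(C(C)=O)c2OCOC)C=C(C)C[C@@H]1C(=O)ON3C(=O)c4ccccc4C3=O | intermediate (not isolated)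
18 | [2,4-bis(methoxymethoxy)phenyl]zinc iodide | COCOc1ccc([Zn]I)c(OCOC)c1 | intermediate (not isolated)
19 | TMSE (3S,4R,5S)-3-[3-acetyl-2,6-bis(methoxymethoxy)phenyl]-5-[2,4-bis(methoxymethoxy)phenyl]-1-methylcyclohex-1-ene-4-carboxylate | C[Si](C)(C)CCOC(=O)[C@H]2[C@@H](c3c(OCOC)ccc(C(C)=O)c3OCOC)C=C(C)C[C@@H]2c2ccc(OCOC)cc2OCOC | intermediate
20 | (3S,4R,5S)-3-[3-acetyl-2,6-bis(methoxymethoxy)phenyl]-5-[2,4-bis(methoxymethoxy)phenyl]-1-methylcyclohex-1-ene-4-carboxylic acid | OC(=O)[C@H]2[C@@H](c3c(OCOC)ccc(C(C)=O)c3OCOC)C=C(C)C[C@@H]2c2ccc(OCOC)cc2OCOC | intermediate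
21 | S-phenyl thioester of acid 20 | O=C(Sc1ccccc1)[C@H]2[C@@H](c3c(OCOC)ccc(C(C)=O)c3OCOC)C=C(C)C[C@@H]2c2ccc(OCOC)cc2OCOC | intermediate
22 | prenyl bromide (1-bromo-3-methylbut-2-ene) | CC(C)=CCBr | starting material
23 | 2-lithio-1,3-bis(methoxymethoxy)benzene | [Li]c1c(OCOC)cccc1OCOC | intermediate (not isolated)
24 | 1,3-bis(methoxymethoxy)-2-(3-methylbut-2-enyl)benzene | COCOc1cccc(OCOC)c1CC=C(C)C | intermediate
25 | pinacol [3,5-bis(methoxymethoxy)-4-(3-methylbut-2-enyl)phenyl]boronate | COCOc1cc(B2OC(C)(C)C(C)(C)O2)cc(OCOC)c1CC=C(C)C | intermediate (not isolated)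
26 | [3,5-bis(methoxymethoxy)-4-(3-methylbut-2-enyl)phenyl]boronic acid | COCOc1cc(B(O)O)cc(OCOC)c1CC=C(C)C | intermediate
27 | hexa-MOM diketone (3S,4R,5S) | CC(C)=CCc1c(OCOC)cc(C(=O)[C@H]2[C@@H](c3c(OCOC)ccc(C(C)=O)c3OCOC)C=C(C)C[C@@H]2c2ccc(OCOC)cc2OCOC)cc1OCOC | intermediate
28 | 4-bromophenol | Oc1ccc(Br)cc1 | starting material
29 | 1-bromo-4-(methoxymethoxy)benzene | COCOc1ccc(Br)cc1 | intermediate
30 | [4-(methoxymethoxy)phenyl]lithium | [Li]c1ccc(OCOC)cc1 | intermediate (not isolated)
31 | 4-(methoxymethoxy)benzaldehyde | COCOc1ccc(C=O)cc1 | intermediate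
32 | hepta-MOM ether of the target (3S,4R,5S; E-enone) | CC(C)=CCc1c(OCOC)cc(C(=O)[C@H]2[C@@H](c3c(OCOC)ccc(C(=O)/C=C/c4ccc(OCOC)cc4)c3OCOC)C=C(C)C[C@@H]2c2ccc(OCOC)cc2OCOC)cc1OCOC | intermediate
33 | target (3S,4R,5S in the cyclohexene locants used here) | CC(C)=CCc1c(O)cc(C(=O)[C@H]2[C@@H](c3c(O)ccc(C(=O)/C=C/c4ccc(O)cc4)c3O)C=C(C)C[C@@H]2c2ccc(O)cc2O)cc1O | target

## Step count and risks

Total step count: 22.
Longest linear sequence: 13 steps (steps 1, 2, 3, 4, 5, 6, 10, 13, 14, 15, 18, 21, 22).

Steps most likely to fail: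

**Step 10 (the proposed new Pd-catalysed arylative lactone opening).** The risks are slow transmetalation of the di-ortho-substituted arylzinc, loss of a β-hydrogen from the allylpalladium intermediate to give a diene, and attack at C1. The fallback uses known organocopper chemistry, sets out from 12 and 8 and rejoins the route at 20. Reduce 12 (NaBH4, MeOH, 0 °C) to 1-[3-iodo-2,4-bis(methoxymethoxy)phenyl]ethanol F1 and silylate it (TBSCl, imidazole, DMF) to its tert-butyldimethylsilyl ether F2. Convert F2 by iodine–magnesium exchange (i-PrMgCl·LiCl, THF, −20 °C) into the arylmagnesium chloride F3 and open lactone 8 with it under CuBr·SMe2 catalysis (20 mol %, THF, −30 °C). This is the long-established anti-SN2' opening of allylic lactones by Grignard reagents and gives the same 3,4-cis-4,5-trans arrangement in the silyl-ether acid F4. Carry F4 through the conditions of step 13, by way of its N-acyloxyphthalimide ester F5 and nickel-catalysed coupling with 18, to the ring-B ester F6. Remove both silyl groups with TBAF to give the hydroxy acid F7, and oxidize the benzylic alcohol (MnO2, CH2Cl2) to 20.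

**Step 18 (acyl cross-coupling at a carbonyl flanked by two aryl-bearing carbons).** Oxidative addition or transmetalation may be too slow, or the acylpalladium may lose CO. The fallback replaces acyl coupling by addition and oxidation, sets out from 21 and 26 and rejoins at 27. Reduce thioester 21 to the aldehyde F8 (Fukuyama reduction: Et3SiH, palladium on carbon (Pd/C), acetone, 25 °C). Add boronic acid 26 to it by rhodium-catalysed 1,2-addition ([Rh(OH)(cod)]2, dioxane/H2O, 60 °C), under which the aldehyde reacts and the acetyl group does not, to give the secondary alcohol F9 as a mixture of carbinol epimers. Oxidize F9 (Dess–Martin periodinane, NaHCO3, CH2Cl2) to 27.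

**Step 22 (sevenfold acidic MOM removal on an acid-sensitive polyphenol).** The risks are chroman formation from the prenyl group and its neighbouring phenols, flavanone closure of the 2'-hydroxychalcone, and cyclization of a ring-A phenol onto the C4 ketone or the ring alkene. The fallback is a two-stage, non-protic unmasking that sets out from 32 and rejoins at 33. Exchange all MOM ethers for trimethylsilyl ethers with Me3SiOTf and 2,2'-bipyridyl (CH2Cl2, 0 °C → rt), which proceeds through N-(methoxymethyl)bipyridinium intermediates, to give the hepta(trimethylsilyl) ether F10. Hydrolyse the aryl silyl ethers with H2O/MeOH at neutral pH to 33.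

## Further compounds

F1 | step 10 | 1-[3-iodo-2,4-bis(methoxymethoxy)phenyl]ethanol | CC(O)c1ccc(OCOC)c(I)c1OCOC
F2 | step 10 | tert-butyldimethylsilyl ether of F1 | CC(O[Si](C)(C)C(C)(C)C)c1ccc(OCOC)c(I)c1OCOC
F3 | step 10 | arylmagnesium chloride from F2 | CC(O[Si](C)(C)C(C)(C)C)c1ccc(OCOC)c([Mg]Cl)c1OCOC
F4 | step 10 | silyl-ether acid (analogue of 14 with CH(OTBS)CH3 in place of acetyl) | C[Si](C)(C)CCOC(=O)[C@H]1[C@@H](c2c(OCOC)ccc(C(C)O[Si](C)(C)C(C)(C)C)c2OCOC)C=C(C)C[C@@H]1C(=O)O
F5 | step 10 | N-acyloxyphthalimide ester of F4 | C[Si](C)(C)CCOC(=O)[C@H]1[C@@H](c2c(OCOC)ccc(C(C)O[Si](C)(C)C(C)(C)C)c2OCOC)C=C(C)C[C@@H]1C(=O)ON3C(=O)c4ccccc4C3=O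
F6 | step 10 | ring-B ester (analogue of 19 with CH(OTBS)CH3 in place of acetyl) | C[Si](C)(C)CCOC(=O)[C@H]2[C@@H](c3c(OCOC)ccc(C(C)O[Si](C)(C)C(C)(C)C)c3OCOC)C=C(C)C[C@@H]2c2ccc(OCOC)cc2OCOC
F7 | step 10 | hydroxy acid (analogue of 20 with CH(OH)CH3 in place of acetyl) | OC(=O)[C@H]2[C@@H](c3c(OCOC)ccc(C(C)O)c3OCOC)C=C(C)C[C@@H]2c2ccc(OCOC)cc2OCOC
F8 | step 18 | C4 aldehyde from thioester 21 | O=C[C@H]2[C@@H](c3c(OCOC)ccc(C(C)=O)c3OCOC)C=C(C)C[C@@H]2c2ccc(OCOC)cc2OCOC
F9 | step 18 | secondary alcohol from F8 and 26 (carbinol epimers) | CC(C)=CCc1c(OCOC)cc(C(O)[C@H]2[C@@H](c3c(OCOC)ccc(C(C)=O)c3OCOC)C=C(C)C[C@@H]2c2ccc(OCOC)cc2OCOC)cc1OCOC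
F10 | step 22 | hepta(trimethylsilyl) ether of the target | CC(C)=CCc1c(O[Si](C)(C)C)cc(C(=O)[C@H]2[C@@H](c3c(O[Si](C)(C)C)ccc(C(=O)/C=C/c4ccc(O[Si](C)(C)C)cc4)c3O[Si](C)(C)C)C=C(C)C[C@@H]2c2ccc(O[Si](C)(C)C)cc2O[Si](C)(C)C)cc1O[Si](C)(C)C
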